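**Strategy.** The C8–C2' biaryl bond is never made by coupling. C8 (ring A of unit 1, the 8-linked flavone), C2' and C1' (ring B of unit 2, the other flavone), C2 of unit 2 and the oxygen on C8a coincide with C4a, C4, C3, C2 and O1 of a 5,7-dioxygenated coumarin. Phloroglucinol, being symmetric, forms this coumarin as a single isomer. The key step grows ring B of unit 2 onto the coumarin: the carbanion of the 4-methyl group (C3') acylates the ester carbon (C4') of a 3-propanoate chain. One operation closes the carbocycle and places its oxygen at C4'. The precursor is ethyl 5,7-bis(benzyloxy)-4-methylcoumarin-3-propanoate.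

Key step: step 3

Assumption: the SMILES shows no stereocentre and fixes no configuration at the hindered C8–C2' axis, so the biaryl is carried through and delivered without axial stereocontrol.

Step 1
Reactants: 1 phloroglucinol; 2 diethyl 2-acetylglutarate
Product: 3 ethyl 3-(5,7-dihydroxy-4-methyl-2-oxo-2H-chromen-3-yl)propanoate
Conditions: dry HCl, abs. EtOH, 0 °C → rt
Reagents that add atoms: none
Why: Pechmann condensation, in which the very electron-rich symmetric phenol reacts with the beta-keto ester unit of 2 (transesterification, ring attack on the ketone, dehydration) to give the only possible coumarin, while the remote ester stays an ethyl ester in ethanolic HCl.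

Step 2
Reactants: 3 ethyl 3-(5,7-dihydroxy-4-methyl-2-oxo-2H-chromen-3-yl)propanoate
Product: 4 ethyl 3-[5,7-bis(benzyloxy)-4-methyl-2-oxo-2H-chromen-3-yl]propanoate
Conditions: BnBr (2.5 equiv), K2CO3 (3 equiv), DMF, 60 °C
Reagents that add atoms: benzyl bromide, BrCc1ccccc1
Why: Williamson ether synthesis on two acidic coumarin phenols, with benzyl chosen because it tolerates the strong bases, iodine and Brønsted acids used later and can be removed at the end without touching the two aryl methyl ethers.

Step 3
Reactants: 4 ethyl 3-[5,7-bis(benzyloxy)-4-methyl-2-oxo-2H-chromen-3-yl]propanoate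
Product: 5 1,3-bis(benzyloxy)-7,8-dihydro-6H-benzo[c]chromene-6,9(10H)-dione
Conditions: LiN(SiMe3)2 (2.5 equiv), THF (0.02 M), Ar, −78 °C → rt; then 1 M HCl, 0 °C
Reagents that add atoms: none
Why: Proposed new method: LiN(SiMe3)2 removes a proton from the C4 methyl group, which the lactone carbonyl acidifies vinylogously, the exocyclic CH2 terminus of the extended dienolate adds to the side-chain ester, and after loss of ethoxide the second equivalent of base converts the ketone into its doubly stabilised C10 enolate, which drains the Claisen equilibrium. The closest known reactions are gamma-deprotonation of 4-methylcoumarins with intermolecular acylation or aldol trapping and the ordinary Dieckmann cyclisation, and the new element is their intramolecular vinylogous combination. The single ring closes in a 6-(enolendo)-exo-trig mode, favoured because the C3=C4 double bond keeps nucleophile and electrophile on the same side. No stereocentre is formed. The step needs site selectivity among the gamma terminus, the alpha terminus (C3) of the same dienolate and the ester alpha-enolate, and chemoselectivity for the ester over the lactone carbonyl; attack from C3 on the ester or from the ester alpha-carbon on the lactone could only build four-membered rings, and with a silazide base these deprotonations are reversible, so the material should funnel through the six-membered closure. High dilution suppresses intermolecular Claisen condensation, and the benzyl ethers offer no acidic or electrophilic site.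

Step 4
Reactants: 5 1,3-bis(benzyloxy)-7,8-dihydro-6H-benzo[c]chromene-6,9(10H)-dione
Product: 6 1,3-bis(benzyloxy)-9-methoxy-6H-benzo[c]chromen-6-one
Conditions: I2 (2 equiv), MeOH–toluene, reflux
Reagents that add atoms: methanol, CO
Why: Iodine–methanol oxidative aromatisation as established for Hagemann-type 4-oxocyclohexenecarboxylates, in which acid-catalysed formation of the methyl dienol ether, iodination and loss of HI turn the C9 ketone directly into the C4' methyl ether, while the planar biaryl lactone has no tendency to stay opened by methanol.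

Step 5
Reactants: 7 2',4',6'-trihydroxyacetophenone
Product: 8 1-[2,4-bis(benzyloxy)-6-hydroxyphenyl]ethan-1-one
Conditions: BnBr (2.1 equiv), K2CO3 (2.2 equiv), DMF, rt → 50 °C
Reagents that add atoms: benzyl bromide, BrCc1ccccc1
Why: Williamson etherification that stops after two benzylations because the remaining hydroxyl is hydrogen-bonded to the acetyl group, which leaves free exactly the phenol that becomes O1 of unit 2.

Step 6
Reactants: 6 1,3-bis(benzyloxy)-9-methoxy-6H-benzo[c]chromen-6-one; 8 1-[2,4-bis(benzyloxy)-6-hydroxyphenyl]ethan-1-one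
Product: 9 1-[2,4-bis(benzyloxy)-6-hydroxyphenyl]-3-[2',4'-bis(benzyloxy)-6'-hydroxy-5-methoxybiphenyl-2-yl]propane-1,3-dione
Conditions: 8 (1.1 equiv), LiN(SiMe3)2 (3.5 equiv), THF, −78 → −10 °C; add 6, −78 °C → rt; then 1 M HCl
Reagents that add atoms: none
Why: Crossed Claisen acylation of the phenoxide–enolate dianion of 8 by an aryl ester, which should be clean because 6 has no acidic C–H, its bay-strained lactone expels an aryloxide that stays in the molecule, and deprotonation of the new 1,3-diketone by the third equivalent of base makes the opening irreversible.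

Step 7
Reactants: 9 1-[2,4-bis(benzyloxy)-6-hydroxyphenyl]-3-[2',4'-bis(benzyloxy)-6'-hydroxy-5-methoxybiphenyl-2-yl]propane-1,3-dione
Product: 10 3,5-bis(benzyloxy)-2-(2-{3-[2,4-bis(benzyloxy)-6-hydroxyphenyl]-3-oxopropanoyl}-5-methoxyphenyl)phenyl acetate
Conditions: Ac2O (1.1 equiv), pyridine, CH2Cl2, 0 °C
Reagents that add atoms: acetic anhydride, CC(=O)OC(C)=O
Why: Chemoselective O-acetylation of the one unchelated phenol (the other phenol and the diketone enol sit in six-membered hydrogen-bond chelates), where the acetate both stops this phenol from competing for the future C2 carbonyl of unit 2 in step 8 and stores the acetyl group needed in step 9.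

Step 8
Reactants: 10 3,5-bis(benzyloxy)-2-(2-{3-[2,4-bis(benzyloxy)-6-hydroxyphenyl]-3-oxopropanoyl}-5-methoxyphenyl)phenyl acetate
Product: 11 3,5-bis(benzyloxy)-2-{2-[5,7-bis(benzyloxy)-4-oxo-4H-chromen-2-yl]-5-methoxyphenyl}phenyl acetate
Conditions: TsOH·H2O (0.1 equiv), toluene, reflux, Dean–Stark
Reagents that add atoms: none
Why: Acid-catalysed cyclodehydration of an o-hydroxyaryl 1,3-diketone (the closing stage of the Baker–Venkataraman flavone synthesis), in which the only free phenol adds to the distal carbonyl and azeotropic removal of water gives the pyrone of unit 2 while sparing the aryl acetate and the benzyl ethers.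

Step 9
Reactants: 11 3,5-bis(benzyloxy)-2-{2-[5,7-bis(benzyloxy)-4-oxo-4H-chromen-2-yl]-5-methoxyphenyl}phenyl acetate
Product: 13 2-[3'-acetyl-4',6'-bis(benzyloxy)-2'-hydroxy-5-methoxybiphenyl-2-yl]-5,7-bis(benzyloxy)-4H-chromen-4-one, via difluoroboron chelate 12 (not isolated)
Conditions: BF3·OEt2 (6 equiv), ClCH2CH2Cl, 50 °C; then MeOH–H2O, 60 °C
Reagents that add atoms: none
Why: Fries rearrangement that moves the acetyl group to the only free position ortho to its oxygen (the future C4a of unit 1), since the crowded para ketone forms reversibly whereas the ortho isomer is trapped as chelate 12, and BF3, which cannot bind in a bidentate way and meets no soft nucleophile here, should leave the aryl benzyl ethers intact at this temperature.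

Step 10
Reactants: 13 2-[3'-acetyl-4',6'-bis(benzyloxy)-2'-hydroxy-5-methoxybiphenyl-2-yl]-5,7-bis(benzyloxy)-4H-chromen-4-one; 14 4-methoxybenzoyl chloride
Product: 15 1-{4',6'-bis(benzyloxy)-2-[5,7-bis(benzyloxy)-4-oxo-4H-chromen-2-yl]-2'-hydroxy-5-methoxybiphenyl-3'-yl}-3-(4-methoxyphenyl)propane-1,3-dione
Conditions: LiN(SiMe3)2 (3.2 equiv), THF, −78 → −10 °C; 14 (1.1 equiv), −78 °C → rt; then 1 M HCl
Reagents that add atoms: none
Why: Acylation of the lithium phenoxide–enolate dianion of an o-hydroxyacetophenone with an aroyl chloride (one-flask variant of the Baker–Venkataraman sequence) gives the 1,3-diketone directly, and the low temperature and absence of hydroxide spare the pyrone of unit 2, which a Claisen–Schmidt route would expose to alkali for a long time.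

Step 11
Reactants: 15 1-{4',6'-bis(benzyloxy)-2-[5,7-bis(benzyloxy)-4-oxo-4H-chromen-2-yl]-2'-hydroxy-5-methoxybiphenyl-3'-yl}-3-(4-methoxyphenyl)propane-1,3-dione
Product: 16 5,7-bis(benzyloxy)-8-{2-[5,7-bis(benzyloxy)-4-oxo-4H-chromen-2-yl]-5-methoxyphenyl}-2-(4-methoxyphenyl)-4H-chromen-4-one
Conditions: TsOH·H2O (0.1 equiv), toluene, reflux, Dean–Stark
Reagents that add atoms: none
Why: The same acid-catalysed cyclodehydration as in step 8, where the hydroxyl next to the biaryl axis is the only free one flanking the ketone, so ring closure can give only the 8-aryl and not the 6-aryl flavone.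

Step 12
Reactants: 16 5,7-bis(benzyloxy)-8-{2-[5,7-bis(benzyloxy)-4-oxo-4H-chromen-2-yl]-5-methoxyphenyl}-2-(4-methoxyphenyl)-4H-chromen-4-one
Product: 17 5,7-dihydroxy-8-[2-(5,7-dihydroxy-4-oxo-4H-chromen-2-yl)-5-methoxyphenyl]-2-(4-methoxyphenyl)-4H-chromen-4-one (CNP0394081.0)
Conditions: BCl3 (10 equiv), C6HMe5 (12 equiv), CH2Cl2, −78 °C; then MeOH–H2O
Reagents that add atoms: none
Why: Lewis-acid debenzylation with BCl3 and pentamethylbenzene as benzyl-cation scavenger should cleave the four benzyl ethers at −78 °C, where the two aryl methyl ethers, neither next to a carbonyl group, are not attacked and no Wessely–Moser isomerisation can occur.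

**Compound list**

1 | phloroglucinol | Oc1cc(O)cc(O)c1 | starting material
2 | diethyl 2-acetylglutarate | CCOC(=O)CCC(C(C)=O)C(=O)OCC | starting material
3 | ethyl 3-(5,7-dihydroxy-4-methyl-2-oxo-2H-chromen-3-yl)propanoate | CCOC(=O)CCc1c(C)c2c(O)cc(O)cc2oc1=O | intermediate
4 | ethyl 3-[5,7-bis(benzyloxy)-4-methyl-2-oxo-2H-chromen-3-yl]propanoate | CCOC(=O)CCc1c(C)c2c(OCc3ccccc3)cc(OCc3ccccc3)cc2oc1=O | intermediate
5 | 1,3-bis(benzyloxy)-7,8-dihydro-6H-benzo[c]chromene-6,9(10H)-dione | O=C1CCc2c(C1)c1c(OCc3ccccc3)cc(OCc3ccccc3)cc1oc2=O | intermediate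
6 | 1,3-bis(benzyloxy)-9-methoxy-6H-benzo[c]chromen-6-one | COc1ccc2c(c1)c1c(OCc3ccccc3)cc(OCc3ccccc3)cc1oc2=O | intermediate
7 | 2',4',6'-trihydroxyacetophenone | CC(=O)c1c(O)cc(O)cc1O | starting material
8 | 1-[2,4-bis(benzyloxy)-6-hydroxyphenyl]ethan-1-one | CC(=O)c1c(O)cc(OCc2ccccc2)cc1OCc1ccccc1 | intermediate
9 | 1-[2,4-bis(benzyloxy)-6-hydroxyphenyl]-3-[2',4'-bis(benzyloxy)-6'-hydroxy-5-methoxybiphenyl-2-yl]propane-1,3-dione | COc1ccc(C(=O)CC(=O)c2c(O)cc(OCc3ccccc3)cc2OCc2ccccc2)c(c1)-c1c(O)cc(OCc2ccccc2)cc1OCc1ccccc1 | intermediate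
10 | 3,5-bis(benzyloxy)-2-(2-{3-[2,4-bis(benzyloxy)-6-hydroxyphenyl]-3-oxopropanoyl}-5-methoxyphenyl)phenyl acetate | COc1ccc(C(=O)CC(=O)c2c(O)cc(OCc3ccccc3)cc2OCc2ccccc2)c(c1)-c1c(OC(C)=O)cc(OCc2ccccc2)cc1OCc1ccccc1 | intermediate
11 | 3,5-bis(benzyloxy)-2-{2-[5,7-bis(benzyloxy)-4-oxo-4H-chromen-2-yl]-5-methoxyphenyl}phenyl acetate | COc1ccc(-c2cc(=O)c3c(OCc4ccccc4)cc(OCc4ccccc4)cc3o2)c(c1)-c1c(OC(C)=O)cc(OCc2ccccc2)cc1OCc1ccccc1 | intermediate
12 | difluoroboron chelate of 13 (O–BF2 bridge between the phenol oxygen and the acetyl oxygen; not isolated) | CC1=[O+][B-](F)(F)Oc2c1c(OCc1ccccc1)cc(OCc1ccccc1)c2-c1cc(OC)ccc1-c1cc(=O)c2c(OCc3ccccc3)cc(OCc3ccccc3)cc2o1 | intermediate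
13 | 2-[3'-acetyl-4',6'-bis(benzyloxy)-2'-hydroxy-5-methoxybiphenyl-2-yl]-5,7-bis(benzyloxy)-4H-chromen-4-one | CC(=O)c1c(O)c(-c2cc(OC)ccc2-c2cc(=O)c3c(OCc4ccccc4)cc(OCc4ccccc4)cc3o2)c(OCc2ccccc2)cc1OCc1ccccc1 | intermediate
14 | 4-methoxybenzoyl chloride | COc1ccc(C(=O)Cl)cc1 | starting material
15 | 1-{4',6'-bis(benzyloxy)-2-[5,7-bis(benzyloxy)-4-oxo-4H-chromen-2-yl]-2'-hydroxy-5-methoxybiphenyl-3'-yl}-3-(4-methoxyphenyl)propane-1,3-dione | COc1ccc(cc1)C(=O)CC(=O)c1c(O)c(-c2cc(OC)ccc2-c2cc(=O)c3c(OCc4ccccc4)cc(OCc4ccccc4)cc3o2)c(OCc2ccccc2)cc1OCc1ccccc1 | intermediate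
16 | 5,7-bis(benzyloxy)-8-{2-[5,7-bis(benzyloxy)-4-oxo-4H-chromen-2-yl]-5-methoxyphenyl}-2-(4-methoxyphenyl)-4H-chromen-4-one | COc1ccc(-c2cc(=O)c3c(OCc4ccccc4)cc(OCc4ccccc4)c(-c4cc(OC)ccc4-c4cc(=O)c5c(OCc6ccccc6)cc(OCc6ccccc6)cc5o4)c3o2)cc1 | intermediate
17 | 5,7-dihydroxy-8-[2-(5,7-dihydroxy-4-oxo-4H-chromen-2-yl)-5-methoxyphenyl]-2-(4-methoxyphenyl)-4H-chromen-4-one (CNP0394081.0) | COc1ccc(-c2cc(=O)c3c(O)cc(O)c(-c4cc(OC)ccc4-c4cc(=O)c5c(O)cc(O)cc5o4)c3o2)cc1 | target

Total step count: 12. Longest linear sequence: 11 (steps 1–4 and 6–12; step 5 is a one-step branch).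

**Steps most likely to fail**

Risk 1, step 3 (the new method): the dienolate may form without closing the ring. Ester enolisation, intermolecular Claisen condensation, or opening of the lactone by the released ethoxide could take over. The fallback uses known chemistry, sets out from 1 and comes back at 6. A Hurtley condensation of phloroglucinol 1 with commercial 2-bromo-4-methoxybenzoic acid (CuSO4 cat., aq NaOH, reflux) arylates a ring carbon of 1. On acidification the product lactonises to 1,3-dihydroxy-9-methoxy-6H-benzo[c]chromen-6-one F1. Benzylation (BnBr, K2CO3, DMF) then gives 6.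

Risk 2, step 9: benzyl groups may be lost or migrate under the Lewis acid, or the acyl group may transfer to the position para to the oxygen. The fallback avoids Friedel–Crafts chemistry, sets out from 11 and comes back at 16. K2CO3 in MeOH removes the acetate to give 5,7-bis(benzyloxy)-2-[2',4'-bis(benzyloxy)-6'-hydroxy-5-methoxybiphenyl-2-yl]-4H-chromen-4-one F2. N-Iodosuccinimide (MeCN, 0 °C) should iodinate the less crowded position ortho to the hydroxyl, giving 5,7-bis(benzyloxy)-2-[4',6'-bis(benzyloxy)-2'-hydroxy-3'-iodo-5-methoxybiphenyl-2-yl]-4H-chromen-4-one F3. A carbonylative Sonogashira annulation with 4-ethynylanisole (PdCl2(PPh3)2, CO 1 atm, Et2NH, 60 °C) forms the o-hydroxyaryl ynone. The amine steers this ynone into 6-endo closure, which gives 16 directly.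

Risk 3, step 4: the benzyloxy-substituted ring may be iodinated, the HI formed may cleave benzyl ethers, or poor solubility in methanol may slow enol ether formation. The fallback separates oxidation from methylation, sets out from 5 and comes back at 6. Dehydrogenation with DDQ (1,4-dioxane, rt → 60 °C) gives 1,3-bis(benzyloxy)-9-hydroxy-6H-benzo[c]chromen-6-one F4. O-Methylation with MeI and K2CO3 in acetone then gives 6.

**Further compounds**

F1 | step 3 | 1,3-dihydroxy-9-methoxy-6H-benzo[c]chromen-6-one | COc1ccc2c(c1)c1c(O)cc(O)cc1oc2=O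
F2 | step 9 | 5,7-bis(benzyloxy)-2-[2',4'-bis(benzyloxy)-6'-hydroxy-5-methoxybiphenyl-2-yl]-4H-chromen-4-one | COc1ccc(-c2cc(=O)c3c(OCc4ccccc4)cc(OCc4ccccc4)cc3o2)c(c1)-c1c(O)cc(OCc2ccccc2)cc1OCc1ccccc1
F3 | step 9 | 5,7-bis(benzyloxy)-2-[4',6'-bis(benzyloxy)-2'-hydroxy-3'-iodo-5-methoxybiphenyl-2-yl]-4H-chromen-4-one | COc1ccc(-c2cc(=O)c3c(OCc4ccccc4)cc(OCc4ccccc4)cc3o2)c(c1)-c1c(O)c(I)c(OCc2ccccc2)cc1OCc1ccccc1
F4 | step 4 | 1,3-bis(benzyloxy)-9-hydroxy-6H-benzo[c]chromen-6-one | Oc1ccc2c(c1)c1c(OCc3ccccc3)cc(OCc3ccccc3)cc1oc2=O
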